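**Retrosynthetic overview** (numbers follow the forward route)
1. Chain-to-ring C–C disconnection: 1-bromononadecane 1 and 3-ethoxycyclohex-2-en-1-one 2 (through Grignard reagent 3 and 1,2-adduct 4) account for enone 5.
2. C–O disconnection, the stereo-defining one: the tertiary C–O bond of the carbinol is made on 5 by enantioselective epoxidation, giving cis-epoxy ketone 6.
3. No further skeletal bond: target 7 is a constitutional isomer of 6 (both C25H46O2); the oxirane Cα–O bond is exchanged for the C2=C3 double bond in one palladium-catalysed internal-redox isomerisation.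
4. Ring order: the six-membered carbocycle is bought with 2; the oxirane is closed in step 2 and opened in step 3.

Assumption: the target is the (S)-enantiomer as drawn, and the quinine-derived amine salt is taken to give the (1S,6S)-epoxide; if its facial sense is opposite on this substrate, the quinidine-derived pseudoenantiomer is used under the same conditions.

**Step 1**
Reactants: 1 1-bromononadecane; 2 3-ethoxycyclohex-2-en-1-one
Product: 5 3-nonadecylcyclohex-2-en-1-one, via nonadecylmagnesium bromide 3 (not isolated), via 3-ethoxy-1-nonadecylcyclohex-2-en-1-ol 4 (not isolated)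
Conditions: Mg, I2 (cat.), THF, reflux; then 2, THF, 0 °C to rt; then 1 M aq. HCl, rt
Reagents that add atoms: water, SMILES O
Why: Stork–Danheiser alkylative transposition: the Grignard reagent adds 1,2 to the vinylogous ester, and acid hydrolysis of the enol ether carbinol (loss of ethanol, carbonyl oxygen from water) unmasks the 3-alkyl enone; the stereocentre of racemic 4 is destroyed, so none is carried forward.

**Step 2**
Reactants: 5 3-nonadecylcyclohex-2-en-1-one
Product: 6 (1S,6S)-6-nonadecyl-7-oxabicyclo[4.1.0]heptan-2-one
Conditions: 9-amino-9-deoxy-epi-quinine (10 mol %), CF3CO2H (20 mol %), 50% aq. H2O2 (1.5 equiv), 1,4-dioxane, 50 °C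
Reagents that add atoms: hydrogen peroxide, SMILES OO
Why: Amine-catalysed asymmetric Weitz–Scheffer epoxidation: the chiral primary ammonium salt forms an iminium ion with the enone, hydrogen peroxide adds to one face of C3 to make the tertiary C–O bond, and the peroxy enamine closes to the cis-epoxide, fixing the future carbinol carbon as S; simple 3-alkylcyclohex-2-enones are, to my recollection, established substrates for this catalyst class.

**Step 3**
Reactants: 6 (1S,6S)-6-nonadecyl-7-oxabicyclo[4.1.0]heptan-2-one
Product: 7 (5S)-5-hydroxy-5-nonadecylcyclohex-2-en-1-one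
Conditions: Pd(PPh3)4 (5 mol %), dppe (5 mol %), tBuCO2H (20 mol %), MeCN–toluene 1:1, 80 °C, argon
Reagents that add atoms: none
Why: Proposed new method: the oxirane serves as the internal oxidant for a palladium-catalysed α′,β′-dehydrogenation of its own ketone – zerovalent palladium adds oxidatively to the Cα–O bond C1–O7 (the opening step of the known palladium-catalysed isomerisation of α,β-epoxy ketones to 1,3-diketones and of their palladium/formate hydrogenolysis to aldols), the usual β-hydride exit to a diketone is closed because C6 bears no hydrogen, pivalic acid/pivalate relays a proton from C3 to C1 so that the divalent palladium enolate shifts to the only other enolisable carbon C3, and β-hydride elimination from C4 (as in Saegusa–Ito and Tsuji enolate dehydrogenations) followed by O–H reductive elimination releases 7 and zerovalent palladium; the C6–O bond is never broken, so the S configuration set in step 2 is retained (locants are those of 6).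

**Compound list**
1 | 1-bromononadecane | CCCCCCCCCCCCCCCCCCCBr | starting material
2 | 3-ethoxycyclohex-2-en-1-one | CCOC1=CC(=O)CCC1 | starting material
3 | nonadecylmagnesium bromide | CCCCCCCCCCCCCCCCCCC[Mg]Br | intermediate
4 | 3-ethoxy-1-nonadecylcyclohex-2-en-1-ol (racemic) | CCCCCCCCCCCCCCCCCCCC1(O)CCCC(OCC)=C1 | intermediate
5 | 3-nonadecylcyclohex-2-en-1-one | CCCCCCCCCCCCCCCCCCCC1=CC(=O)CCC1 | intermediate
6 | (1S,6S)-6-nonadecyl-7-oxabicyclo[4.1.0]heptan-2-one | CCCCCCCCCCCCCCCCCCC[C@]12CCCC(=O)[C@H]1O2 | intermediate
7 | (5S)-5-hydroxy-5-nonadecylcyclohex-2-en-1-one | CCCCCCCCCCCCCCCCCCC[C@]1(O)CC=CC(=O)C1 | target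

**Step count:** 3 steps in total; longest linear sequence 3 steps.

**Steps most likely to fail and their fallbacks**

Risk A (step 3, the proposed isomerisation). After oxidative addition the palladium enolate may fail to turn over, lose hydroxide to return 5, undergo retro-aldol opening, or the product may dehydrate and aromatise to the meta-alkylphenol. The fallback uses known reactions only, sets out from 6 and comes back to the route at 7. Kinetic enolisation of 6 at its only enolisable carbon (LiN(iPr)2, Me3SiCl, THF, –78 °C) gives trimethyl{[(1S,6S)-6-nonadecyl-7-oxabicyclo[4.1.0]hept-2-en-2-yl]oxy}silane F1. Saegusa–Ito oxidation (Pd(OAc)2, 1.05 equiv, MeCN–THF, rt) gives (1S,6S)-6-nonadecyl-7-oxabicyclo[4.1.0]hept-3-en-2-one F2. Reductive cleavage of the Cα–O bond (SmI2, 2.2 equiv, THF–MeOH, –90 °C) then gives 7 with the carbinol configuration untouched.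

Risk B (step 2, the epoxidation). Iminium formation with the hindered, waxy enone may be slow and the ee may fall short. The fallback replaces direct C–O formation by C–B formation with stereoretentive oxidation, sets out from 5 and comes back at 7, bypassing 6. Copper-catalysed enantioselective conjugate borylation ([Cu(MeCN)4]PF6, the QuinoxP* enantiomer that gives the R boronate, LiOtBu, B2pin2, MeOH, DMSO–THF, rt) gives (R)-3-nonadecyl-3-(4,4,5,5-tetramethyl-1,3,2-dioxaborolan-2-yl)cyclohexan-1-one F3. Oxidation with NaBO3·4H2O in THF–water proceeds with retention to (S)-3-hydroxy-3-nonadecylcyclohexan-1-one F4. Dehydrogenation with IBX and 4-methoxypyridine N-oxide in DMSO at rt gives 7; only the C5–C6 side can be desaturated because the carbinol carbon has no hydrogen.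

Risk C (step 1, Grignard addition). Wurtz coupling and poor solubility of the long-chain Grignard reagent may depress the yield. The fallback changes carbonyl addition/transposition into an sp3–sp2 cross-coupling, sets out from 1 and comes back at 5. Zinc insertion (Zn dust activated with 1,2-dibromoethane and Me3SiCl, LiCl, THF, 50 °C) gives nonadecylzinc bromide F5. Negishi coupling (Pd(dppf)Cl2, 2 mol %, THF, 50 °C) with purchased 3-bromocyclohex-2-en-1-one (O=C1CCCC(Br)=C1) then gives 5 directly.

**Further compounds**
F1 | step 3 | trimethyl{[(1S,6S)-6-nonadecyl-7-oxabicyclo[4.1.0]hept-2-en-2-yl]oxy}silane | CCCCCCCCCCCCCCCCCCC[C@]12CCC=C(O[Si](C)(C)C)[C@H]1O2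
F2 | step 3 | (1S,6S)-6-nonadecyl-7-oxabicyclo[4.1.0]hept-3-en-2-one | CCCCCCCCCCCCCCCCCCC[C@]12CC=CC(=O)[C@H]1O2
F3 | step 2 | (R)-3-nonadecyl-3-(4,4,5,5-tetramethyl-1,3,2-dioxaborolan-2-yl)cyclohexan-1-one | CCCCCCCCCCCCCCCCCCC[C@]1(B2OC(C)(C)C(C)(C)O2)CCCC(=O)C1
F4 | step 2 | (S)-3-hydroxy-3-nonadecylcyclohexan-1-one | CCCCCCCCCCCCCCCCCCC[C@]1(O)CCCC(=O)C1
F5 | step 1 | nonadecylzinc bromide | CCCCCCCCCCCCCCCCCCC[Zn]Br
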